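A direct plan would build the cyclohexene from small pieces and add its features one at a time.
It would allylate an α-quaternary aldehyde asymmetrically to set the carbinol carbon, extend the chain, and close the ring by metathesis to the silyloxy enone A1.
A1 would be methylenated to the exocyclic diene A2, and A2 hydroborated to the primary alcohol A3, which would be etherified with umbelliferone, desilylated and acylated.
Weakest would be the run-up to A1: about eight operations, mostly oxidation-level and protecting-group changes, would be spent on a ring with one stereocentre.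
Next would be the hydroboration of A2: the only step that would set the ring CH carbon would rest on a small facial bias beside a quaternary carbon, across a conjugated diene, on material ten steps old.
Third would be the methylenation of A1: a carbanion would have to add to a carbonyl wedged between a quaternary carbon and a substituted alkene carbon, where γ-deprotonation to the dienolate would compete.

**Plan of the new route**
Locants: C1 = ring CH bearing C7H2–O–coumarin, C2 = C(CH3)=, C3 = CH=, C4 = CH2, C5 = CH–O–acyl, C6 = C(CH3)2; C1'–C7' are the geranyl chain locants (C2' becomes C1, C6' becomes C5, C7' becomes C6, C1' becomes C7).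
The retrosynthesis cuts the aryl ether bond O–C7, then the two ester bonds at O–C5 and O–C7, and last the ring bond C1–C6 together with a C3–H bond, which unfolds the ring into the 6',7'-oxirane of geranyl acetate.
The feature that allows this: C5 (oxygen-bearing) and C6 (gem-dimethyl) are the two carbons of a 2,2-dimethyloxirane, C1–C2(CH3)=C3 is what a trisubstituted alkene leaves after attack through C1 and proton loss at C3, and C1–C7 with the three methyls form a head-to-tail geranyl chain.
The cyclohexene, the only ring that has to be made, arises in one step from an open chain with C1 and C5 already in place; the coumarin is bought as umbelliferone and joined last.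
C1 is set in the ring closure itself by the (E)-alkene geometry relative to C5, so neither a hydroboration nor a carbonyl methylenation occurs, and the one protecting group, the acetate, comes with the purchased ester, so the run-up is a single step.

Key step: step 2

Remark: geranyl acetate is taken as the pure (E)-isomer, because the alkene geometry becomes the configuration of C1 (the (Z)-isomer would give the trans ring).

Step 1
Reactants: 1 geranyl acetate [(2E)-3,7-dimethylocta-2,6-dien-1-yl acetate]
Product: 2 (2E)-5-[(2R)-3,3-dimethyloxiran-2-yl]-3-methylpent-2-en-1-yl acetate [(R)-6,7-epoxygeranyl acetate]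
Conditions: D-fructose-derived Shi ketone (1,2:4,5-di-O-isopropylidene-β-D-erythro-2,3-hexodiulo-2,6-pyranose, 30 mol %), Oxone (2KHSO5·KHSO4·K2SO4, 1.4 equiv), K2CO3, Bu4NHSO4 (4 mol %), MeCN–CH2(OMe)2, aq Na2B4O7/Na2EDTA buffer (pH 10.5), 0 °C
Reagents that add atoms: potassium peroxymonosulfate (KHSO5, the active component of Oxone), [K+].OOS(=O)(=O)[O-]
Why: In this Shi asymmetric epoxidation the chiral dioxirane made from the ketone and KHSO5 transfers oxygen through a spiro transition state to the electron-rich 6',7'-alkene (the 2',3'-alkene is deactivated by the allylic acetate) on the face that gives the (R)-oxirane, the sense this ketone shows with trisubstituted and trans-disubstituted alkenes.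

Step 2
Reactants: 2 (2E)-5-[(2R)-3,3-dimethyloxiran-2-yl]-3-methylpent-2-en-1-yl acetate
Product: 3 [(1S,5R)-5-hydroxy-2,6,6-trimethylcyclohex-2-en-1-yl]methyl acetate
Conditions: ZrCl4 (1.5 equiv), CH2Cl2, −20 to 0 °C; sat. aq NaHCO3; chromatography on AgNO3-impregnated SiO2
Reagents that add atoms: none
Why: ZrCl4 binds the oxirane oxygen, the tertiary C7'–O bond lengthens, and C2' of the 2',3'-alkene attacks C7' from the side opposite to oxygen, which forms the ring bond C1–C6 and a tertiary cation at C3' (the future C2) that loses the adjacent ring proton at C4' (the future C3) to give the trisubstituted ring alkene. The closest known reaction type is the Lewis-acid-promoted biomimetic epoxide-initiated cation–olefin cyclization of terminal epoxy polyprenyl acetates, for which ZrCl4 in CH2Cl2 is an established promoter on epoxygeranyl esters. The cyclohexene closes 6-endo-trig with respect to the alkene and with Markovnikov opening of the oxirane at its tertiary carbon, so that the former C6'–C7' bond becomes the ring bond C5–C6. C5 keeps the (R) configuration of the oxirane because its C–O bond is never broken, and C1 is set by the chair transition state, in which anti opening places the C5–O bond equatorial and the (E) geometry places C1'H2OAc equatorial, hence cis to the oxygen, which is (S). The step needs cyclization to outrun the 1,2-hydride shift of the activated oxirane and needs proton loss from C3 instead of from the methyl group; the first is secured by the 1,5 relation of the alkene to the oxirane carbon and by the still nucleophilic trisubstituted alkene, the second only by the Zaitsev preference, so the exocyclic isomer is the expected minor companion and is removed on AgNO3–silica. The acetate keeps the C1' oxygen from acting as a nucleophile and should survive ZrCl4 at low temperature.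

Step 3
Reactants: 3 [(1S,5R)-5-hydroxy-2,6,6-trimethylcyclohex-2-en-1-yl]methyl acetate; 4 3-methylbutanoyl chloride (isovaleryl chloride)
Product: 5 (1R,5S)-5-[(acetyloxy)methyl]-4,6,6-trimethylcyclohex-3-en-1-yl 3-methylbutanoate
Conditions: 4 (1.5 equiv), pyridine (3 equiv), DMAP (0.2 equiv), CH2Cl2, 0 °C to rt
Reagents that add atoms: none
Why: DMAP-catalysed acylation (nucleophilic acyl-transfer catalysis) esterifies the neopentylic C5 hydroxyl at oxygen, so C5 keeps its configuration, and from here on the isovalerate is both a part of the target and the protection of O–C5.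

Step 4
Reactants: 5 (1R,5S)-5-[(acetyloxy)methyl]-4,6,6-trimethylcyclohex-3-en-1-yl 3-methylbutanoate
Product: 6 (1R,5S)-5-(hydroxymethyl)-4,6,6-trimethylcyclohex-3-en-1-yl 3-methylbutanoate
Conditions: K2CO3 (0.3 equiv), MeOH, 0 °C, TLC control; AcOH quench
Reagents that add atoms: none
Why: Base-catalysed transesterification (methanolysis) should tell the two esters apart kinetically, because the acetyl group on the primary C7 oxygen is exchanged far faster than the β-branched acyl group on the neopentylic secondary C5 oxygen, and the low temperature and substoichiometric carbonate leave both stereocentres untouched.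

Step 5
Reactants: 6 (1R,5S)-5-(hydroxymethyl)-4,6,6-trimethylcyclohex-3-en-1-yl 3-methylbutanoate; 7 umbelliferone (7-hydroxy-2H-chromen-2-one)
Product: 8 (1R,5S)-4,6,6-trimethyl-5-{[(2-oxo-2H-chromen-7-yl)oxy]methyl}cyclohex-3-en-1-yl 3-methylbutanoate (target)
Conditions: 7 (1.3 equiv), PPh3 (1.5 equiv), DIAD (1.5 equiv), THF, 0 °C to rt
Reagents that add atoms: none
Why: In this Mitsunobu etherification the acidic phenol (pKa about 8) protonates the betaine and its phenoxide displaces the alkoxyphosphonium ion in an SN2 step at C7, which is not a stereocentre, under neutral conditions that leave the isovalerate, the lactone, C1 and C5 untouched.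

**Compound list**
1 | geranyl acetate, (2E)-3,7-dimethylocta-2,6-dien-1-yl acetate | CC(C)=CCC/C(C)=C/COC(C)=O | starting material
2 | (2E)-5-[(2R)-3,3-dimethyloxiran-2-yl]-3-methylpent-2-en-1-yl acetate | CC1(C)O[C@@H]1CC/C(C)=C/COC(C)=O | intermediate
3 | [(1S,5R)-5-hydroxy-2,6,6-trimethylcyclohex-2-en-1-yl]methyl acetate | CC1=CC[C@@H](O)C(C)(C)[C@H]1COC(C)=O | intermediate
4 | 3-methylbutanoyl chloride | CC(C)CC(=O)Cl | starting material
5 | (1R,5S)-5-[(acetyloxy)methyl]-4,6,6-trimethylcyclohex-3-en-1-yl 3-methylbutanoate | CC1=CC[C@@H](OC(=O)CC(C)C)C(C)(C)[C@H]1COC(C)=O | intermediate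
6 | (1R,5S)-5-(hydroxymethyl)-4,6,6-trimethylcyclohex-3-en-1-yl 3-methylbutanoate | CC1=CC[C@@H](OC(=O)CC(C)C)C(C)(C)[C@H]1CO | intermediate
7 | umbelliferone (7-hydroxy-2H-chromen-2-one) | Oc1ccc2ccc(=O)oc2c1 | starting material
8 | (1R,5S)-4,6,6-trimethyl-5-{[(2-oxo-2H-chromen-7-yl)oxy]methyl}cyclohex-3-en-1-yl 3-methylbutanoate | CC1=CC[C@@H](OC(=O)CC(C)C)C(C)(C)[C@H]1COc1ccc2ccc(=O)oc2c1 | target

Total step count: 5. Longest linear sequence: 5 steps (1 to 8).

**Steps most likely to fail**

Step 2 (key step). The cation may lose a proton from the methyl group instead of from C3 and give the exocyclic alkene. The activated oxirane may also undergo a 1,2-hydride shift (Meinwald rearrangement) before the alkene attacks, or the cation may be captured by oxygen. The fallback separates ring closure from alkene placement and sets out from 2. Cp2TiCl (trivalent titanium, made in the flask from Cp2TiCl2 and Mn dust, THF, rt) would open the oxirane homolytically at the tertiary carbon. The tertiary radical would add 6-endo to C2' through the same chair, and the cyclized tertiary radical, trapped by a second Cp2TiCl, would eliminate toward the methyl group. This should give [(1S,3R)-3-hydroxy-2,2-dimethyl-6-methylidenecyclohexyl]methyl acetate F1 with the same cis configuration. A cobalt hydride hydrogen-atom-transfer isomerization (chloro[N,N'-bis(3,5-di-tert-butylsalicylidene)cyclohexane-1,2-diaminato]cobalt 5 mol %, PhSiH3 5 mol %, benzene, rt) would then move the 1,1-disubstituted alkene one position into the ring. It is expected to go to the side of the unhindered C3H2 and not toward the C1–H that is flanked by the quaternary carbon, which returns to the route at 3.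

Step 4. Methanolysis may go on to the second ester, or the base may cause the isovaleryl group to migrate from O–C5 to the freed, cis-disposed C7 hydroxyl. The fallback avoids any stage with two esters and sets out from 3. Complete methanolysis (K2CO3, MeOH, rt) would give (1R,5S)-5-(hydroxymethyl)-4,6,6-trimethylcyclohex-3-en-1-ol F2. tBuPh2SiCl and imidazole in CH2Cl2 would silylate only the primary hydroxyl and give (1R,5S)-5-({[tert-butyl(diphenyl)silyl]oxy}methyl)-4,6,6-trimethylcyclohex-3-en-1-ol F3. Compound 4, pyridine and DMAP would then acylate O–C5 to (1R,5S)-5-({[tert-butyl(diphenyl)silyl]oxy}methyl)-4,6,6-trimethylcyclohex-3-en-1-yl 3-methylbutanoate F4. HF·pyridine in THF at 0 °C would remove the silyl group under acidic conditions that do not favour acyl migration, returning to the route at 6.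

Step 5. The SN2 displacement at the β-branched C7 may be slow, so that the alkoxyphosphonium ion eliminates toward the conjugated exocyclic diene or alkylates the reduced azodicarboxylate. The fallback makes the aryl–oxygen bond instead of the alkyl–oxygen bond and sets out from 6. Palladium-catalysed C–O cross-coupling with purchased 7-bromo-2H-chromen-2-one F5 ([Pd(cinnamyl)Cl]2 1 mol %, RockPhos 3 mol %, Cs2CO3, toluene, 70 °C) would leave C7 as a spectator carbon and arrive directly at 8.

Further compounds
F1 | step 2 | [(1S,3R)-3-hydroxy-2,2-dimethyl-6-methylidenecyclohexyl]methyl acetate | C=C1CC[C@@H](O)C(C)(C)[C@H]1COC(C)=O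
F2 | step 4 | (1R,5S)-5-(hydroxymethyl)-4,6,6-trimethylcyclohex-3-en-1-ol | CC1=CC[C@@H](O)C(C)(C)[C@H]1CO
F3 | step 4 | (1R,5S)-5-({[tert-butyl(diphenyl)silyl]oxy}methyl)-4,6,6-trimethylcyclohex-3-en-1-ol | CC1=CC[C@@H](O)C(C)(C)[C@H]1CO[Si](c1ccccc1)(c1ccccc1)C(C)(C)C
F4 | step 4 | (1R,5S)-5-({[tert-butyl(diphenyl)silyl]oxy}methyl)-4,6,6-trimethylcyclohex-3-en-1-yl 3-methylbutanoate | CC1=CC[C@@H](OC(=O)CC(C)C)C(C)(C)[C@H]1CO[Si](c1ccccc1)(c1ccccc1)C(C)(C)C
F5 | step 5 | 7-bromo-2H-chromen-2-one | Brc1ccc2ccc(=O)oc2c1
A1 | direct plan | (5R)-5-{[tert-butyl(dimethyl)silyl]oxy}-2,6,6-trimethylcyclohex-2-en-1-one | CC1=CC[C@@H](O[Si](C)(C)C(C)(C)C)C(C)(C)C1=O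
A2 | direct plan | tert-butyl(dimethyl){[(1R)-4,6,6-trimethyl-5-methylidenecyclohex-3-en-1-yl]oxy}silane | CC1=CC[C@@H](O[Si](C)(C)C(C)(C)C)C(C)(C)C1=C
A3 | direct plan | [(1S,5R)-5-{[tert-butyl(dimethyl)silyl]oxy}-2,6,6-trimethylcyclohex-2-en-1-yl]methanol | CC1=CC[C@@H](O[Si](C)(C)C(C)(C)C)C(C)(C)[C@H]1CO
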